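The trimer is cut at its two C15–O ester and three C11–O ether bonds into one 15-silyloxy-drim-8(12)-en-11-al, used three times, and two (R)-malate-derived isocitrates. Everything rests on closing ring B of that drimane by its C8–C9 bond: a gold-catalysed 6-exo-dig addition of a methyl enol ether (C9=C11) to a terminal alkyne (C8≡C12) in a ring-A seco precursor cut from dehydroabietic acid. The step exploits the β,γ-unsaturated array O–C11–C9(H)–C8(=C12H2) of ring B: one operation closes the ring, creates the exocyclic methylene, sets C9 and unveils the C11 aldehyde for reductive etherification.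

Key step: step 10

Remark: drimane numbering is used (C11 on C9, C12 = exocyclic methylene carbon on C8, C15 = the oxygenated 4α-CH2); isocitrate carbons are C1′ (ether CH), C2′ (central CH) and C3′ (CH2); enol ether 8 and its successors are assumed to be usable as E/Z mixtures, since both isomers converge on aldehyde 12.

**Part A – drimane aldehyde 12**

Step 1
Reactants: 1 dehydroabietic acid
Product: 2 methyl dehydroabietate
Conditions: MeI, K2CO3, DMF, rt
Reagents that add atoms: iodomethane, CI
Why: SN2 O-alkylation of the carboxylate esterifies the hindered tertiary acid, and this ester later distinguishes C15 from the two carboxyls made in step 2.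

Step 2
Reactants: 2 methyl dehydroabietate
Product: 3 seco diacid
Conditions: RuCl3·xH2O (cat.), NaIO4 (excess), CCl4/MeCN/H2O, rt
Reagents that add atoms: sodium periodate, [Na+].[O-]I(=O)(=O)=O; water, O
Why: RuO4 made in situ should degrade the electron-rich trialkylbenzene ring to carboxylic acids at its two ring-fusion carbons (arene-to-carboxylic-acid degradation), which cuts C8–C9 and leaves the ring-A stereocentres C4, C5 and C10 of the chiral pool untouched.

Step 3
Reactants: 3 seco diacid
Product: 4 seco diol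
Conditions: BH3·SMe2, THF, 0 °C → rt; aqueous work-up
Reagents that add atoms: none
Why: Borane reduces carboxylic acids much faster than the hindered tertiary methyl ester (chemoselective acid reduction).

Step 4
Reactants: 4 seco diol
Product: 5 seco hydroxy aldehyde
Conditions: 2,2,6,6-tetramethylpiperidin-1-oxyl (cat.), PhI(OAc)2, CH2Cl2, 0 °C → rt
Reagents that add atoms: none
Why: The bulky oxoammonium oxidant (nitroxyl-catalysed alcohol oxidation) should take the unhindered C8 alcohol and leave the neopentyl C9 alcohol on the quaternary C10.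

Step 5
Reactants: 5 seco hydroxy aldehyde
Product: 6 seco alkynol
Conditions: dimethyl (1-diazo-2-oxopropyl)phosphonate, K2CO3, MeOH, 0 °C → rt
Reagents that add atoms: dimethyl (1-diazo-2-oxopropyl)phosphonate, COP(=O)(OC)C(=[N+]=[N-])C(C)=O
Why: Ohira–Bestmann homologation turns the aldehyde carbon C8 into a terminal alkyne by adding C12 under base too mild to touch the hindered ester.

Step 6
Reactants: 6 seco alkynol
Product: 7 seco alkynal
Conditions: Dess–Martin periodinane, NaHCO3, CH2Cl2, rt
Reagents that add atoms: none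
Why: Dess–Martin oxidation of the neopentyl alcohol gives an aldehyde without α-hydrogen, which can neither epimerise nor undergo aldol reactions.

Step 7
Reactants: 7 seco alkynal
Product: 8 seco enol ether ester
Conditions: Ph3P(CH2OMe)Cl, KN(SiMe3)2, THF, 0 °C
Reagents that add atoms: (methoxymethyl)triphenylphosphonium chloride, COC[P+](c1ccccc1)(c1ccccc1)c1ccccc1.[Cl-]
Why: Wittig olefination with the methoxymethylene ylide adds C11 as an enol ether to the hindered, non-enolisable aldehyde.

Step 8
Reactants: 8 seco enol ether ester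
Product: 9 seco enol ether alcohol
Conditions: LiAlH4, THF, 0 °C → reflux
Reagents that add atoms: none
Why: Hydride reduction of the hindered C4 ester gives the 4α-hydroxymethyl group (C15) while enol ether and alkyne are inert.

Step 9
Reactants: 9 seco enol ether alcohol
Product: 10 seco enol ether silyl ether
Conditions: TBSCl, imidazole, DMF, rt
Reagents that add atoms: tert-butyldimethylsilyl chloride, CC(C)(C)[Si](C)(C)Cl
Why: Silylation masks the C15 hydroxyl for the etherification and esterification steps, and the silyl ether is later removed by fluoride without touching any ester.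

Step 10
Reactants: 10 seco enol ether silyl ether
Product: 12 15-(tert-butyldimethylsilyloxy)drim-8(12)-en-11-al, via C11 methyl hemiacetal 11 (not isolated)
Conditions: Ph3PAuCl (5 mol %), AgSbF6 (5 mol %), CH2Cl2/H2O 10:1, rt
Reagents that add atoms: water, O
Why: Cationic monovalent gold activates the terminal alkyne and the enol ether carbon C9 adds anti to gold at the internal alkyne carbon C8, which gives an oxocarbenium ion at C11 and a vinylgold at C12; water traps the oxocarbenium ion, protodeauration releases the C8=C12 methylene and hemiacetal 11 collapses to the aldehyde. The closest known reaction type is the gold-catalysed Conia-ene-type carbocyclisation of enol ethers onto alkynes, together with the hydroxycyclisation of 1,7-enynes. Ring B closes in the 6-exo-dig mode, the only mode that leaves the methylene exocyclic on C8. The new stereocentre C9 is controlled by the ring-A chair: the arms on C5 and C10 are trans-diequatorial, so ring B should form trans-fused through a chair-like transition state with C11 pseudo-equatorial (9β-CHO, 9α-H), away from the axial H-5 and H-7. The step needs exo over endo attack, secured by the terminal alkyne and the four-atom tether, and kinetic control at C9, secured by the absence of base, so that neither epimerisation nor migration of the alkene into conjugation with the aldehyde should occur.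

**Part B – isocitrate blocks 17 and 21**

Step 11
Reactants: 13 (R)-2-(2,2-dimethyl-5-oxo-1,3-dioxolan-4-yl)acetic acid
Product: 14 tert-butyl (R)-2-(2,2-dimethyl-5-oxo-1,3-dioxolan-4-yl)acetate
Conditions: tert-butyl 2,2,2-trichloroacetimidate, BF3·OEt2 (cat.), CH2Cl2/cyclohexane, rt
Reagents that add atoms: tert-butyl 2,2,2-trichloroacetimidate, CC(C)(C)OC(=N)C(Cl)(Cl)Cl
Why: Acid-catalysed tert-butylation by the trichloroacetimidate esterifies the free carboxyl while the dioxolanone keeps the hydroxyl and C1 carboxyl of malic acid masked.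

Step 12
Reactants: 14 tert-butyl dioxolanone ester
Product: 15 4-tert-butyl 1-methyl (R)-malate
Conditions: NaOMe (cat.), MeOH, 0 °C
Reagents that add atoms: methanol, CO
Why: Methoxide opens the activated dioxolanone carbonyl (acetal-ester methanolysis) to the methyl ester and free hydroxyl, while the tert-butyl ester is inert.

Step 13
Reactants: 15 4-tert-butyl 1-methyl (R)-malate
Product: 17 3-allyl 2-tert-butyl 1-methyl (1R,2S)-1-(trimethylsilyloxy)propane-1,2,3-tricarboxylate, via lithium alkoxide 16 (not isolated)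
Conditions: LiN(SiMe3)2 (2.2 equiv), THF, −78 → −20 °C; BrCH2CO2CH2CH=CH2, −78 °C; then Me3SiCl, −78 → 0 °C
Reagents that add atoms: allyl bromoacetate, C=CCOC(=O)CBr; chlorotrimethylsilane, C[Si](C)(C)Cl
Why: Fráter–Seebach alkylation of the chelated alkoxide–enolate dianion should take place anti to the C1′ substituent and set C2′ as S, and silylation in the same flask prevents lactonisation of the alkoxide onto the new ester.

Step 14
Reactants: 13 (R)-2-(2,2-dimethyl-5-oxo-1,3-dioxolan-4-yl)acetic acid
Product: 18 allyl (R)-2-(2,2-dimethyl-5-oxo-1,3-dioxolan-4-yl)acetate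
Conditions: allyl bromide, K2CO3, acetone, rt
Reagents that add atoms: allyl bromide, C=CCBr
Why: SN2 alkylation of the carboxylate gives the allyl ester without opening the dioxolanone.

Step 15
Reactants: 18 allyl dioxolanone ester
Product: 19 4-allyl 1-methyl (R)-malate
Conditions: NaOMe (cat.), MeOH, −20 → 0 °C, short contact time
Reagents that add atoms: methanol, CO
Why: The dioxolanone carbonyl is far more electrophilic than the allyl ester, so brief methanolysis should open only the ring.

Step 16
Reactants: 19 4-allyl 1-methyl (R)-malate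
Product: 21 2-allyl 1,3-dimethyl (1R,2S)-1-(trimethylsilyloxy)propane-1,2,3-tricarboxylate, via lithium alkoxide 20 (not isolated)
Conditions: LiN(SiMe3)2 (2.2 equiv), THF, −78 → −40 °C; BrCH2CO2Me, −78 °C; then Me3SiCl, −78 → 0 °C
Reagents that add atoms: methyl bromoacetate, COC(=O)CBr; chlorotrimethylsilane, C[Si](C)(C)Cl
Why: The same Fráter–Seebach alkylation sets C2′ (S) anti to the C1′ substituent, and the low temperature keeps the allyl ester enolate from rearranging.

**Part C – monomers 24 and 26**

Step 17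
Reactants: 12 drimane aldehyde; 17 silyl ether of the 2′-tert-butyl 3′-allyl isocitrate
Product: 22 drimanyl isocitrate ether (2′-tert-butyl, 3′-allyl, 15-O-TBS)
Conditions: Et3SiH, Me3SiOTf (cat.), CH2Cl2, −78 °C
Reagents that add atoms: none
Why: Reductive etherification: the silyl triflate condenses aldehyde and silyl ether to an oxocarbenium ion that the silane reduces at once, which forms the C11–O bond without base and without touching C1′, C2′ or C9.

Step 18
Reactants: 22 drimanyl isocitrate ether
Product: 24 monomer acid (free C2′ carboxyl), via trimethylsilyl ester 23 (not isolated)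
Conditions: Me3SiOTf, 2,6-lutidine, CH2Cl2, 0 °C; then pH 4 aqueous buffer
Reagents that add atoms: none
Why: Silyl-triflate-mediated cleavage of the tert-butyl ester (loss of isobutene) under lutidine buffering should spare the methyl and allyl esters, the silyl ether and the exocyclic alkene.

Step 19
Reactants: 12 drimane aldehyde; 21 silyl ether of the 2′-allyl 3′-methyl isocitrate
Product: 25 drimanyl isocitrate ether (2′-allyl, 3′-methyl, 15-O-TBS)
Conditions: Et3SiH, Me3SiOTf (cat.), CH2Cl2, −78 °C
Reagents that add atoms: none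
Why: The same reductive etherification attaches the fully esterified isocitrate of the first unit.

Step 20
Reactants: 25 drimanyl isocitrate ether
Product: 26 monomer alcohol (free 15-OH)
Conditions: HF·pyridine, pyridine/THF, 0 °C → rt
Reagents that add atoms: none
Why: Fluoride desilylation frees the neopentyl C15 hydroxyl under conditions that leave all esters and the alkene alone.

**Part D – assembly**

Step 21
Reactants: 26 monomer alcohol; 24 monomer acid
Product: 27 dimer silyl ether
Conditions: 2-methyl-6-nitrobenzoic anhydride, 4-(dimethylamino)pyridine, Et3N, CH2Cl2, rt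
Reagents that add atoms: none
Why: Shiina esterification (mixed anhydride, acyl transfer by the aminopyridine) joins the hindered C2′ acid to the neopentyl C15 hydroxyl at room temperature, mild enough to avoid β-elimination of the C1′ ether.

Step 22
Reactants: 27 dimer silyl ether
Product: 28 dimer alcohol
Conditions: HF·pyridine, pyridine/THF, 0 °C → rt
Reagents that add atoms: none
Why: Fluoride desilylation frees the C15 hydroxyl of the second drimane unit only.

Step 23
Reactants: 28 dimer alcohol; 24 monomer acid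
Product: 29 trimer silyl ether
Conditions: 2-methyl-6-nitrobenzoic anhydride, 4-(dimethylamino)pyridine, Et3N, CH2Cl2, rt
Reagents that add atoms: none
Why: A second Shiina esterification adds the third unit through its C2′ carboxyl.

Step 24
Reactants: 29 trimer silyl ether
Product: 30 trimer alcohol (tri-allyl ester)
Conditions: HF·pyridine, pyridine/THF, 0 °C → rt
Reagents that add atoms: none
Why: Fluoride desilylation frees the C15 hydroxyl of the terminal drimane unit.

Step 25
Reactants: 30 trimer alcohol (tri-allyl ester)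
Product: 31 target
Conditions: Pd(PPh3)4 (cat.), morpholine, THF, rt; then dilute aqueous citric acid
Reagents that add atoms: none
Why: Tsuji–Trost-type deallylation: zerovalent palladium ionises the three allyl esters and morpholine traps the allyl groups, while the methyl esters, the two inter-unit esters and the alkenes stay intact.

**Compound list**

1 | dehydroabietic acid, abieta-8,11,13-trien-18-oic acid (4β-CH3, 4α-CO2H, 5α-H, 10β-CH3) | CC(C)c1ccc2c(c1)CC[C@H]1[C@](C)(C(=O)O)CCC[C@]21C | starting material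
2 | methyl dehydroabietate | CC(C)c1ccc2c(c1)CC[C@H]1[C@](C)(C(=O)OC)CCC[C@]21C | intermediate
3 | seco diacid: ring A of 2 (4β-CH3, 4α-CO2CH3, 5α-H, 10β-CH3) with CO2H (C9) on C10 and CH2CH2CO2H (C6–C8) on C5; (1S,2R,3R)-2-(2-carboxyethyl)-3-(methoxycarbonyl)-1,3-dimethylcyclohexane-1-carboxylic acid | OC(=O)[C@@]1(C)CCC[C@@](C)(C(=O)OC)[C@@H]1CCC(=O)O | intermediate
4 | seco diol: as 3 with CH2OH (C9) on C10 and (CH2)3OH (C6–C8) on C5 | OC[C@@]1(C)CCC[C@@](C)(C(=O)OC)[C@@H]1CCCO | intermediate
5 | seco hydroxy aldehyde: as 4 with CH2CH2CHO (C8 aldehyde) on C5 | OC[C@@]1(C)CCC[C@@](C)(C(=O)OC)[C@@H]1CCC=O | intermediate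
6 | seco alkynol: as 4 with CH2CH2C≡CH (C8≡C12) on C5 | OC[C@@]1(C)CCC[C@@](C)(C(=O)OC)[C@@H]1CCC#C | intermediate
7 | seco alkynal: as 6 with CHO (C9) on C10 | O=C[C@@]1(C)CCC[C@@](C)(C(=O)OC)[C@@H]1CCC#C | intermediate
8 | seco enol ether ester: as 7 with CH=CH–OCH3 (C9=C11, E/Z) on C10 | COC=C[C@@]1(C)CCC[C@@](C)(C(=O)OC)[C@@H]1CCC#C | intermediate
9 | seco enol ether alcohol: as 8 with 4α-CH2OH (C15) in place of CO2CH3 | COC=C[C@@]1(C)CCC[C@@](C)(CO)[C@@H]1CCC#C | intermediate
10 | seco enol ether silyl ether: 15-O-TBS ether of 9 | COC=C[C@@]1(C)CCC[C@@](C)(CO[Si](C)(C)C(C)(C)C)[C@@H]1CCC#C | intermediate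
11 | C11 methyl hemiacetal of 12 (either C11 epimer) | COC(O)[C@H]1C(=C)CC[C@H]2[C@](C)(CO[Si](C)(C)C(C)(C)C)CCC[C@]12C | intermediate
12 | 15-(tert-butyldimethylsilyloxy)drim-8(12)-en-11-al (9β-CHO, 9α-H, 5α-H, 10β-CH3, 4β-CH3, 4α-CH2OTBS) | O=C[C@H]1C(=C)CC[C@H]2[C@](C)(CO[Si](C)(C)C(C)(C)C)CCC[C@]12C | intermediate
13 | (R)-2-(2,2-dimethyl-5-oxo-1,3-dioxolan-4-yl)acetic acid (acetonide of (R)-malic acid) | CC1(C)O[C@H](CC(=O)O)C(=O)O1 | starting material
14 | tert-butyl (R)-2-(2,2-dimethyl-5-oxo-1,3-dioxolan-4-yl)acetate | CC1(C)O[C@H](CC(=O)OC(C)(C)C)C(=O)O1 | intermediate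
15 | 4-tert-butyl 1-methyl (2R)-2-hydroxybutanedioate | O[C@@H](C(=O)OC)CC(=O)OC(C)(C)C | intermediate
16 | lithium alkoxide of 3-allyl 2-tert-butyl 1-methyl (1R,2S)-1-hydroxypropane-1,2,3-tricarboxylate | [Li+].[O-][C@@H](C(=O)OC)[C@H](CC(=O)OCC=C)C(=O)OC(C)(C)C | intermediate
17 | 3-allyl 2-tert-butyl 1-methyl (1R,2S)-1-(trimethylsilyloxy)propane-1,2,3-tricarboxylate | C[Si](C)(C)O[C@@H](C(=O)OC)[C@H](CC(=O)OCC=C)C(=O)OC(C)(C)C | intermediate
18 | allyl (R)-2-(2,2-dimethyl-5-oxo-1,3-dioxolan-4-yl)acetate | CC1(C)O[C@H](CC(=O)OCC=C)C(=O)O1 | intermediate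
19 | 4-allyl 1-methyl (2R)-2-hydroxybutanedioate | O[C@@H](C(=O)OC)CC(=O)OCC=C | intermediate
20 | lithium alkoxide of 2-allyl 1,3-dimethyl (1R,2S)-1-hydroxypropane-1,2,3-tricarboxylate | [Li+].[O-][C@@H](C(=O)OC)[C@H](CC(=O)OC)C(=O)OCC=C | intermediate
21 | 2-allyl 1,3-dimethyl (1R,2S)-1-(trimethylsilyloxy)propane-1,2,3-tricarboxylate | C[Si](C)(C)O[C@@H](C(=O)OC)[C@H](CC(=O)OC)C(=O)OCC=C | intermediate
22 | 15-O-TBS-drim-8(12)-en-11-yl ether at O1′ of the (1′R,2′S)-isocitrate 1′-methyl 2′-tert-butyl 3′-allyl ester | C=C1CC[C@H]2[C@](C)(CO[Si](C)(C)C(C)(C)C)CCC[C@]2(C)[C@H]1CO[C@@H](C(=O)OC)[C@H](CC(=O)OCC=C)C(=O)OC(C)(C)C | intermediate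
23 | 2′-trimethylsilyl ester of 24 | C=C1CC[C@H]2[C@](C)(CO[Si](C)(C)C(C)(C)C)CCC[C@]2(C)[C@H]1CO[C@@H](C(=O)OC)[C@H](CC(=O)OCC=C)C(=O)O[Si](C)(C)C | intermediate
24 | monomer acid: 22 with free C2′ carboxylic acid | C=C1CC[C@H]2[C@](C)(CO[Si](C)(C)C(C)(C)C)CCC[C@]2(C)[C@H]1CO[C@@H](C(=O)OC)[C@H](CC(=O)OCC=C)C(=O)O | intermediate
25 | 15-O-TBS-drim-8(12)-en-11-yl ether at O1′ of the (1′R,2′S)-isocitrate 1′,3′-dimethyl 2′-allyl ester | C=C1CC[C@H]2[C@](C)(CO[Si](C)(C)C(C)(C)C)CCC[C@]2(C)[C@H]1CO[C@@H](C(=O)OC)[C@H](CC(=O)OC)C(=O)OCC=C | intermediate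
26 | monomer alcohol: 25 with free 15-OH | C=C1CC[C@H]2[C@](C)(CO)CCC[C@]2(C)[C@H]1CO[C@@H](C(=O)OC)[C@H](CC(=O)OC)C(=O)OCC=C | intermediate
27 | dimer silyl ether: O15 of 26 acylated by the C2′ carboxyl of 24 | C=C1CC[C@H]2[C@](C)(COC(=O)[C@@H](CC(=O)OCC=C)[C@@H](OC[C@H]3C(=C)CC[C@H]4[C@](C)(CO[Si](C)(C)C(C)(C)C)CCC[C@]34C)C(=O)OC)CCC[C@]2(C)[C@H]1CO[C@@H](C(=O)OC)[C@H](CC(=O)OC)C(=O)OCC=C | intermediate
28 | dimer alcohol: 27 with free 15-OH on the second drimane unit | C=C1CC[C@H]2[C@](C)(COC(=O)[C@@H](CC(=O)OCC=C)[C@@H](OC[C@H]3C(=C)CC[C@H]4[C@](C)(CO)CCC[C@]34C)C(=O)OC)CCC[C@]2(C)[C@H]1CO[C@@H](C(=O)OC)[C@H](CC(=O)OC)C(=O)OCC=C | intermediate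
29 | trimer silyl ether: O15 of 28 acylated by the C2′ carboxyl of 24 | C=C1CC[C@H]2[C@](C)(COC(=O)[C@@H](CC(=O)OCC=C)[C@@H](OC[C@H]3C(=C)CC[C@H]4[C@](C)(COC(=O)[C@@H](CC(=O)OCC=C)[C@@H](OC[C@H]5C(=C)CC[C@H]6[C@](C)(CO[Si](C)(C)C(C)(C)C)CCC[C@]56C)C(=O)OC)CCC[C@]34C)C(=O)OC)CCC[C@]2(C)[C@H]1CO[C@@H](C(=O)OC)[C@H](CC(=O)OC)C(=O)OCC=C | intermediate
30 | trimer alcohol, tri-allyl ester | C=C1CC[C@H]2[C@](C)(COC(=O)[C@@H](CC(=O)OCC=C)[C@@H](OC[C@H]3C(=C)CC[C@H]4[C@](C)(COC(=O)[C@@H](CC(=O)OCC=C)[C@@H](OC[C@H]5C(=C)CC[C@H]6[C@](C)(CO)CCC[C@]56C)C(=O)OC)CCC[C@]34C)C(=O)OC)CCC[C@]2(C)[C@H]1CO[C@@H](C(=O)OC)[C@H](CC(=O)OC)C(=O)OCC=C | intermediate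
31 | target | C=C1CC[C@H]2[C@](C)(COC(=O)[C@@H](CC(=O)O)[C@@H](OC[C@H]3C(=C)CC[C@H]4[C@](C)(COC(=O)[C@@H](CC(=O)O)[C@@H](OC[C@H]5C(=C)CC[C@H]6[C@](C)(CO)CCC[C@]56C)C(=O)OC)CCC[C@]34C)C(=O)OC)CCC[C@]2(C)[C@H]1CO[C@@H](C(=O)OC)[C@H](CC(=O)OC)C(=O)O | target

**Totals**

Total step count: 25.
Longest linear sequence: 17 steps (steps 1–10, 17, 18, 21, 22, 23, 24, 25).

**Steps most likely to fail**

Step 10. The face selectivity at C9 in the chair-like transition state may be poor, above all for the Z-enol ether. Once the aldehyde is free, its α-centre may also epimerise, or the C8=C12 bond may migrate into conjugation with the formyl group on the Lewis-acidic metal. The fallback makes and keeps C9 at the ether oxidation level and closes ring B by a radical instead of a cation. It sets out from 7 and comes back at 12. Wittig reaction of 7 with [(4-methoxybenzyloxy)methyl]triphenylphosphonium chloride and KN(SiMe3)2 would give the 4-methoxybenzyl enol ether ester F1. LiAlH4 would give the C15 alcohol F2, and TBSCl with imidazole the silyl ether F3. Bu3SnH with azobisisobutyronitrile in benzene at 80 °C would add a stannyl radical to C12; the C8 vinyl radical would close ring B 6-exo-trig on C9 of the enol ether, and reduction of the α-alkoxy radical would give the vinylstannane F4. Protodestannylation with dilute HCl at 0 °C would give the C11 4-methoxybenzyl ether F5, DDQ in wet CH2Cl2 the C11 alcohol F6, and Dess–Martin oxidation would return to 12.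

Step 17 (the same operation recurs in step 19). The oxocarbenium ion at C11 may lose the C9 proton, which would scramble C9 or move the alkene. The weakly nucleophilic α-silyloxy ester may also fail to condense, and the tert-butyl ester may be cleaved by the silyl triflate. The fallback forms the same C11–O bond by SN2 O-alkylation, so that no cationic centre arises next to C9. It sets out from 12 and 17 and comes back at 22. NaBH4 would reduce 12 to the C11 alcohol F6 (the compound of the first fallback). Tf2O with 2,6-di-tert-butyl-4-methylpyridine would give the C11 triflate F7. Citric acid in MeOH would free the hydroxy triester F8 from 17. F8 would then displace the triflate of F7 in CH2Cl2 in the presence of the same hindered pyridine (O-alkylation of an α-hydroxy ester by a primary triflate, with C1′ untouched) to give 22.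

Step 2. Oxidation at the benzylic C7 methylene may compete with degradation of the unactivated arene, which would lead to a side chain one carbon short, and the reaction may stall before the ring is fully consumed. The fallback first turns the ring into a phenol, which RuO4 degrades much faster. It sets out from 2 and comes back at 3. Friedel–Crafts acetylation (AcCl, AlCl3, CH2Cl2) would give methyl 12-acetyldehydroabietate F9. Baeyer–Villiger oxidation with mCPBA would give the aryl acetate F10, and K2CO3 in MeOH the phenol F11. RuCl3 (cat.) with NaIO4 would then degrade the phenol ring of F11 to the seco diacid 3.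

Further compounds
F1 | step 10 | 4-methoxybenzyl enol ether ester: as 8 with OCH2C6H4OCH3 in place of OCH3 (E/Z) | COc1ccc(COC=C[C@@]2(C)CCC[C@@](C)(C(=O)OC)[C@@H]2CCC#C)cc1
F2 | step 10 | C15 alcohol of F1 | COc1ccc(COC=C[C@@]2(C)CCC[C@@](C)(CO)[C@@H]2CCC#C)cc1
F3 | step 10 | 15-O-TBS ether of F2 | COc1ccc(COC=C[C@@]2(C)CCC[C@@](C)(CO[Si](C)(C)C(C)(C)C)[C@@H]2CCC#C)cc1
F4 | step 10 | 12-(tributylstannyl)-11-O-(4-methoxybenzyl)-15-O-TBS-drim-8(12)-ene-11,15-diol (vinylstannane, E/Z) | CCCC[Sn](CCCC)(CCCC)C=C1CC[C@H]2[C@](C)(CO[Si](C)(C)C(C)(C)C)CCC[C@]2(C)[C@H]1COCc1ccc(OC)cc1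
F5 | step 10 | 11-O-(4-methoxybenzyl)-15-O-TBS-drim-8(12)-ene-11,15-diol | C=C1CC[C@H]2[C@](C)(CO[Si](C)(C)C(C)(C)C)CCC[C@]2(C)[C@H]1COCc1ccc(OC)cc1
F6 | step 10 | 15-O-TBS-drim-8(12)-ene-11,15-diol (C11 alcohol) | C=C1CC[C@H]2[C@](C)(CO[Si](C)(C)C(C)(C)C)CCC[C@]2(C)[C@H]1CO
F7 | step 17 | C11 triflate of F6 | C=C1CC[C@H]2[C@](C)(CO[Si](C)(C)C(C)(C)C)CCC[C@]2(C)[C@H]1COS(=O)(=O)C(F)(F)F
F8 | step 17 | 3-allyl 2-tert-butyl 1-methyl (1R,2S)-1-hydroxypropane-1,2,3-tricarboxylate | O[C@@H](C(=O)OC)[C@H](CC(=O)OCC=C)C(=O)OC(C)(C)C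
F9 | step 2 | methyl 12-acetyldehydroabietate | CC(C)c1c(C(C)=O)cc2c(c1)CC[C@H]1[C@](C)(C(=O)OC)CCC[C@]21C
F10 | step 2 | methyl 12-acetoxydehydroabietate | CC(C)c1c(OC(C)=O)cc2c(c1)CC[C@H]1[C@](C)(C(=O)OC)CCC[C@]21C
F11 | step 2 | methyl 12-hydroxydehydroabietate | CC(C)c1c(O)cc2c(c1)CC[C@H]1[C@](C)(C(=O)OC)CCC[C@]21C
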